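The 14-membered carbocycle is opened at C2–C3 (cembrane numbering: C1 ring-fusion CH, C2 lactone carbinol, C13 acetoxy carbon, C15–C17 lactone arm). The key step exploits the ring junction: C2 of the carbocycle bears the lactone oxygen and adjoins the trisubstituted E alkene C3=C4, so it can be made as an allylic alcohol from a C2 aldehyde and a C3 alkenylchromium. One operation forms C2–C3, closes the 14-membered ring with the alkene geometry preset, and creates the C2 stereocentre. The precursor is an open-chain E-iodotriene bearing the C13 silyl ether, the C1-branched aldehyde and a tert-butyl acetate arm; the lactone ring is closed afterwards.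

Key step: step 12

Design notes:
- The open-chain precursor and the ring-closed hydroxy ester carry C1 and C13 in the same spatial arrangement as the target, so no structural correction is needed. The C2 descriptor reads R before the exocyclic methylene is present and S after it; this is a change of CIP ranking, not an inversion.
- The C2 hydroxyl must end syn to the C1 acetate arm (cis ring fusion).
- The tert-butyl ester is kept so that neither LiBH4 nor the chromium alkoxide acylates prematurely. The lactone is then closed by alkoxide catalysis, not acid, because the C2 carbinol ionises easily to an allyl cation and the macrocyclic 1,5-dienes are prone to acid-triggered transannular cyclisation.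
- The epimerisable aldehyde is made immediately before ring closure and used at once.
- A C2 epimer from the ring closure would be separated there and recycled by oxidation and reduction, not by inversion (see the fallback for step 12).

Assumption: in the two reagent-controlled additions (steps 4 and 12) the catalyst or ligand antipode named is the one expected to give Re-face allylation of the enal and Si-face alkenylation of the C2 aldehyde; if the sense proved opposite on this substrate, the mirror-image catalyst or ligand would be used with no other change.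

Step 1
Reactants: 1 geranyl bromide [(2E)-1-bromo-3,7-dimethylocta-2,6-diene]; 2 1-(trimethylsilyl)propyne
Product: 5 (5E)-6,10-dimethylundeca-5,9-dien-1-yne, via lithiated silylpropyne 3 (not isolated), via silylated dienyne 4 (not isolated)
Conditions: 2, n-BuLi, THF, −78 → −20 °C; 1, −78 °C → rt; then MeOH, K2CO3 (cat.), rt
Reagents that add atoms: none
Why: The propargylic lithium reagent displaces the primary allylic bromide in an SN2 alkylation at its CH2 terminus (the silyl group suppresses the allenyl mode and the 2E alkene of 1 is untouched), and base-catalysed methanolysis then removes the alkynyl silane in the same flask.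

Step 2
Reactants: 5
Product: 7 (1E,5E)-1-iodo-2,6,10-trimethylundeca-1,5,9-triene, via alkenylalane 6 (not isolated)
Conditions: Me3Al (2 equiv), Cp2ZrCl2 (0.25 equiv), CH2Cl2, 0 °C → rt; then I2, THF, −30 → 0 °C
Reagents that add atoms: trimethylaluminium C[Al](C)C; iodine II
Why: Negishi carboalumination adds methyl and aluminium syn across the terminal alkyne with methyl on the internal carbon, and iodinolysis of the C–Al bond with retention fixes the E geometry of the future C3=C4 alkene.

Step 3
Reactants: 7
Product: 9 (2E,6E,10E)-11-iodo-2,6,10-trimethylundeca-2,6,10-trienal, via allylic alcohol 8 (not isolated)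
Conditions: SeO2 (0.1 equiv), t-BuOOH, salicylic acid (0.1 equiv), CH2Cl2, 0 °C → rt; crude mixture, MnO2, CH2Cl2, rt
Reagents that add atoms: tert-butyl hydroperoxide CC(C)(C)OO (oxygen passed on through catalytic selenium dioxide O=[Se]=O)
Why: Riley allylic oxidation (ene reaction, then 2,3-sigmatropic shift) should attack the E-methyl of the terminal isopropylidene group, the most accessible electron-rich alkene with the iodoalkene deactivated, and MnO2 converges the alcohol/aldehyde mixture on the E-enal.

Step 4
Reactants: 9; 10 allylboronic acid pinacol ester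
Product: 12 (4R,5E,9E,13E)-14-iodo-5,9,13-trimethyltetradeca-1,5,9,13-tetraen-4-ol, via pinacol borate ester 11 (not isolated)
Conditions: (R)-3,3'-bis(2,4,6-triisopropylphenyl)-1,1'-binaphthyl-2,2'-diyl hydrogen phosphate (5 mol %), toluene, −30 °C; aq. work-up
Reagents that add atoms: none
Why: Chiral phosphoric acid-catalysed allylboration runs through a closed chair six-membered transition state in which the catalyst binds a boronate oxygen and the formyl hydrogen, exposing the Re face of the enal and setting C13 as R, and any minor antipode becomes a separable diastereomer once the auxiliary is attached in step 8.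

Step 5
Reactants: 12
Product: 13 tert-butyl{[(4R,5E,9E,13E)-14-iodo-5,9,13-trimethyltetradeca-1,5,9,13-tetraen-4-yl]oxy}dimethylsilane
Conditions: TBSCl, imidazole, DMF, rt
Reagents that add atoms: tert-butyldimethylsilyl chloride CC(C)(C)[Si](C)(C)Cl
Why: Imidazole-promoted silylation of the secondary allylic alcohol gives an ether that should withstand the borane, enolate, hydride, chromium and amide-base steps that follow.

Step 6
Reactants: 13
Product: 15 (4R,5E,9E,13E)-4-[(tert-butyldimethylsilyl)oxy]-14-iodo-5,9,13-trimethyltetradeca-5,9,13-trien-1-ol, via alkylborane 14 (not isolated)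
Conditions: 9-BBN, THF, 0 °C → rt; then NaOH, H2O2, 0 °C
Reagents that add atoms: hydrogen peroxide OO
Why: Anti-Markovnikov hydroboration with the bulky 9-BBN is selective for the monosubstituted alkene over the three trisubstituted ones (iodoalkene included), and alkaline peroxide oxidation replaces boron by hydroxyl.

Step 7
Reactants: 15
Product: 17 (4R,5E,9E,13E)-4-[(tert-butyldimethylsilyl)oxy]-14-iodo-5,9,13-trimethyltetradeca-5,9,13-trienoic acid, via aldehyde 16 (not isolated)
Conditions: TEMPO (0.2 equiv), PhI(OAc)2 (2.2 equiv), MeCN/H2O, rt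
Reagents that add atoms: water O
Why: Oxoammonium-mediated oxidation in aqueous acetonitrile takes the primary alcohol through the aldehyde hydrate to the acid without touching the alkenes, the alkenyl iodide or the silyl ether.

Step 8
Reactants: 17; 18 (R)-4-benzyl-1,3-oxazolidin-2-one
Product: 20 (4R)-4-benzyl-3-[(4R,5E,9E,13E)-4-[(tert-butyldimethylsilyl)oxy]-14-iodo-5,9,13-trimethyltetradeca-5,9,13-trienoyl]-1,3-oxazolidin-2-one, via mixed pivalic anhydride 19 (not isolated)
Conditions: PivCl, Et3N, THF, −20 °C; then 18, LiCl, −20 °C → rt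
Reagents that add atoms: none
Why: N-Acylation of the oxazolidinone through the mixed pivalic anhydride with LiCl activation is the standard mild way to attach the auxiliary to an acid that carries sensitive groups.

Step 9
Reactants: 20; 21 tert-butyl bromoacetate
Product: 23 tert-butyl (3S,5R,6E,10E,14E)-3-{[(4R)-4-benzyl-2-oxo-1,3-oxazolidin-3-yl]carbonyl}-5-[(tert-butyldimethylsilyl)oxy]-15-iodo-6,10,14-trimethylpentadeca-6,10,14-trienoate, via sodium enolate 22 (not isolated)
Conditions: NaN(SiMe3)2, THF, −78 °C; 21, −78 → −45 °C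
Reagents that add atoms: none
Why: In this Evans alkylation the chelated Z sodium enolate is attacked by the reactive bromo ester on the face opposite the benzyl group of the (R)-auxiliary, which sets C1 as S, the configuration needed in the target.

Step 10
Reactants: 23
Product: 24 tert-butyl (3S,5R,6E,10E,14E)-5-[(tert-butyldimethylsilyl)oxy]-3-(hydroxymethyl)-15-iodo-6,10,14-trimethylpentadeca-6,10,14-trienoate
Conditions: LiBH4, H2O (1 equiv), Et2O, 0 °C
Reagents that add atoms: none
Why: Reductive cleavage with LiBH4 attacks the activated exocyclic imide carbonyl much faster than the hindered tert-butyl ester, releasing the auxiliary and the primary C2 alcohol without touching C1.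

Step 11
Reactants: 24
Product: 25 tert-butyl (3S,5R,6E,10E,14E)-5-[(tert-butyldimethylsilyl)oxy]-3-formyl-15-iodo-6,10,14-trimethylpentadeca-6,10,14-trienoate
Conditions: Dess–Martin periodinane, CH2Cl2, 0 °C → rt; used at once
Reagents that add atoms: none
Why: Dess–Martin oxidation under non-basic conditions should give the branched aldehyde without epimerising C1 or disturbing the ester, the silyl ether or the alkenyl iodide.

Step 12
Reactants: 25
Product: 27 tert-butyl 2-[(1S,2R,3E,7E,11E,13R)-13-[(tert-butyldimethylsilyl)oxy]-2-hydroxy-4,8,12-trimethylcyclotetradeca-3,7,11-trien-1-yl]acetate, via alkenylchromium 26 (not isolated)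
Conditions: CrCl2 (8 equiv), (S)-N-[2-(4-isopropyl-4,5-dihydro-1,3-oxazol-2-yl)-6-methylphenyl]methanesulfonamide (8.8 equiv), Et3N (8.8 equiv), THF, rt, 1 h; NiCl2 (0.2 equiv); 25 added by syringe pump over 10 h (final 2 mM), rt
Reagents that add atoms: none
Why: Zerovalent nickel, formed from NiCl2 by divalent chromium, inserts into the C3–I bond, the alkenyl group passes with retention to trivalent chromium, and alkenylchromium 26 adds to the C2 aldehyde (Nozaki–Hiyama–Kishi reaction). The closest known reaction type is the chromium-mediated alkenyl iodide–aldehyde macrocyclisation used for cembranoid and other large carbocycles, here run with a chiral sulfonamide ligand on chromium. The 14-membered carbocycle closes in a 14-exo-trig mode at the carbonyl carbon, leaving C3=C4 endocyclic and still E because its geometry was fixed in step 2. The new C2 stereocentre is controlled by the ligand, chosen to direct attack to the Si face of the aldehyde so that the hydroxyl ends syn to the C1 acetate arm, while the adjacent C1 centre is expected to bias the addition only weakly. The step needs chemoselectivity for the aldehyde over the tert-butyl ester and must not epimerise C1: organochromium reagents do not add to esters, the medium is neither acidic nor strongly basic, and the bulky ester keeps the chromium alkoxide from lactonising. Cyclisation should be favoured over oligomerisation by slow addition to high dilution.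

Step 13
Reactants: 27
Product: 29 (3aS,5R,6E,10E,14E,15aR)-5-[(tert-butyldimethylsilyl)oxy]-6,10,14-trimethyl-3a,4,5,8,9,12,13,15a-octahydrocyclotetradeca[b]furan-2(3H)-one, via potassium alkoxide 28 (not isolated)
Conditions: KOt-Bu (0.2 equiv), THF (0.02 M), 0 °C → rt
Reagents that add atoms: none
Why: Alkoxide-catalysed intramolecular transesterification (5-exo-trig attack of the C2 oxygen on the ester carbonyl with loss of tert-butoxide, which carries the chain) closes the γ-lactone without breaking the C2–O bond, so the cis fusion from step 12 is kept and the ionisable allylic carbinol never meets acid.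

Step 14
Reactants: 29
Product: 33 (3aS,5R,6E,10E,14E,15aS)-5-[(tert-butyldimethylsilyl)oxy]-6,10,14-trimethyl-3-methylidene-3a,4,5,8,9,12,13,15a-octahydrocyclotetradeca[b]furan-2(3H)-one, via lithium enolate 30 (not isolated), via Mannich base 31 (not isolated), via ammonium iodide 32 (not isolated)
Conditions: LiN(i-Pr)2, THF, −78 °C; dimethylmethylideneammonium iodide, −78 → 0 °C; crude amine, MeI, MeOH, rt; then aq. NaHCO3/CH2Cl2, rt
Reagents that add atoms: dimethylmethylideneammonium iodide C=[N+](C)C.[I-]
Why: Mannich aminomethylation of the lactone enolate, N-methylation and Hofmann-type elimination is the standard methylenation of γ-butyrolactones, and the transient C15 centre becomes sp2 so no selectivity is required.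

Step 15
Reactants: 33
Product: 34 (3aS,5R,6E,10E,14E,15aS)-5-hydroxy-6,10,14-trimethyl-3-methylidene-3a,4,5,8,9,12,13,15a-octahydrocyclotetradeca[b]furan-2(3H)-one
Conditions: HF·pyridine, pyridine, THF, 0 °C → rt
Reagents that add atoms: none
Why: Fluoride-mediated desilylation with buffered HF·pyridine cleaves the secondary silyl ether at silicon under conditions too weakly basic and nucleophilic to add to the methylene lactone or shift its double bond.

Step 16
Reactants: 34
Product: 35 (3aS,5R,6E,10E,14E,15aS)-6,10,14-trimethyl-3-methylidene-2-oxo-2,3,3a,4,5,8,9,12,13,15a-decahydrocyclotetradeca[b]furan-5-yl acetate (target)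
Conditions: Ac2O, pyridine, DMAP (cat.), CH2Cl2, 0 °C → rt
Reagents that add atoms: acetic anhydride CC(=O)OC(C)=O
Why: DMAP-catalysed O-acylation of the secondary allylic alcohol takes place at oxygen with retention at C13 and completes the target.

Compound list
1 | geranyl bromide, (2E)-1-bromo-3,7-dimethylocta-2,6-diene | CC(C)=CCC/C(C)=C/CBr | starting material
2 | 1-(trimethylsilyl)propyne | CC#C[Si](C)(C)C | starting material
3 | 3-lithio-1-(trimethylsilyl)prop-1-yne | [Li]CC#C[Si](C)(C)C | intermediate
4 | [(5E)-6,10-dimethylundeca-5,9-dien-1-yn-1-yl]trimethylsilane | C[Si](C)(C)C#CCC/C=C(\C)CCC=C(C)C | intermediate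
5 | (5E)-6,10-dimethylundeca-5,9-dien-1-yne | C#CCC/C=C(\C)CCC=C(C)C | intermediate
6 | dimethyl[(1E,5E)-2,6,10-trimethylundeca-1,5,9-trien-1-yl]alane | C[Al](C)/C=C(\C)CC/C=C(\C)CCC=C(C)C | intermediate
7 | (1E,5E)-1-iodo-2,6,10-trimethylundeca-1,5,9-triene | I/C=C(\C)CC/C=C(\C)CCC=C(C)C | intermediate
8 | (2E,6E,10E)-11-iodo-2,6,10-trimethylundeca-2,6,10-trien-1-ol | I/C=C(\C)CC/C=C(\C)CC/C=C(\C)CO | intermediate
9 | (2E,6E,10E)-11-iodo-2,6,10-trimethylundeca-2,6,10-trienal | I/C=C(\C)CC/C=C(\C)CC/C=C(\C)C=O | intermediate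
10 | allylboronic acid pinacol ester | C=CCB1OC(C)(C)C(C)(C)O1 | starting material
11 | 2-{[(4R,5E,9E,13E)-14-iodo-5,9,13-trimethyltetradeca-1,5,9,13-tetraen-4-yl]oxy}-4,4,5,5-tetramethyl-1,3,2-dioxaborolane | I/C=C(\C)CC/C=C(\C)CC/C=C(\C)[C@H](OB1OC(C)(C)C(C)(C)O1)CC=C | intermediate
12 | (4R,5E,9E,13E)-14-iodo-5,9,13-trimethyltetradeca-1,5,9,13-tetraen-4-ol | I/C=C(\C)CC/C=C(\C)CC/C=C(\C)[C@H](O)CC=C | intermediate
13 | tert-butyl{[(4R,5E,9E,13E)-14-iodo-5,9,13-trimethyltetradeca-1,5,9,13-tetraen-4-yl]oxy}dimethylsilane | I/C=C(\C)CC/C=C(\C)CC/C=C(\C)[C@H](O[Si](C)(C)C(C)(C)C)CC=C | intermediate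
14 | 9-[(4R,5E,9E,13E)-4-[(tert-butyldimethylsilyl)oxy]-14-iodo-5,9,13-trimethyltetradeca-5,9,13-trien-1-yl]-9-borabicyclo[3.3.1]nonane | I/C=C(\C)CC/C=C(\C)CC/C=C(\C)[C@H](O[Si](C)(C)C(C)(C)C)CCCB1C2CCCC1CCC2 | intermediate
15 | (4R,5E,9E,13E)-4-[(tert-butyldimethylsilyl)oxy]-14-iodo-5,9,13-trimethyltetradeca-5,9,13-trien-1-ol | I/C=C(\C)CC/C=C(\C)CC/C=C(\C)[C@H](O[Si](C)(C)C(C)(C)C)CCCO | intermediate
16 | (4R,5E,9E,13E)-4-[(tert-butyldimethylsilyl)oxy]-14-iodo-5,9,13-trimethyltetradeca-5,9,13-trienal | I/C=C(\C)CC/C=C(\C)CC/C=C(\C)[C@H](O[Si](C)(C)C(C)(C)C)CCC=O | intermediate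
17 | (4R,5E,9E,13E)-4-[(tert-butyldimethylsilyl)oxy]-14-iodo-5,9,13-trimethyltetradeca-5,9,13-trienoic acid | I/C=C(\C)CC/C=C(\C)CC/C=C(\C)[C@H](O[Si](C)(C)C(C)(C)C)CCC(=O)O | intermediate
18 | (R)-4-benzyl-1,3-oxazolidin-2-one | O=C1OC[C@@H](Cc2ccccc2)N1 | starting material
19 | mixed anhydride of 17 with 2,2-dimethylpropanoic acid | I/C=C(\C)CC/C=C(\C)CC/C=C(\C)[C@H](O[Si](C)(C)C(C)(C)C)CCC(=O)OC(=O)C(C)(C)C | intermediate
20 | (4R)-4-benzyl-3-[(4R,5E,9E,13E)-4-[(tert-butyldimethylsilyl)oxy]-14-iodo-5,9,13-trimethyltetradeca-5,9,13-trienoyl]-1,3-oxazolidin-2-one | I/C=C(\C)CC/C=C(\C)CC/C=C(\C)[C@H](O[Si](C)(C)C(C)(C)C)CCC(=O)N1[C@H](Cc2ccccc2)COC1=O | intermediate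
21 | tert-butyl bromoacetate | BrCC(=O)OC(C)(C)C | starting material
22 | sodium Z-enolate of 20 | I/C=C(\C)CC/C=C(\C)CC/C=C(\C)[C@H](O[Si](C)(C)C(C)(C)C)C/C=C(\[O-])N1[C@H](Cc2ccccc2)COC1=O.[Na+] | intermediate
23 | tert-butyl (3S,5R,6E,10E,14E)-3-{[(4R)-4-benzyl-2-oxo-1,3-oxazolidin-3-yl]carbonyl}-5-[(tert-butyldimethylsilyl)oxy]-15-iodo-6,10,14-trimethylpentadeca-6,10,14-trienoate | I/C=C(\C)CC/C=C(\C)CC/C=C(\C)[C@H](O[Si](C)(C)C(C)(C)C)C[C@@H](CC(=O)OC(C)(C)C)C(=O)N1[C@H](Cc2ccccc2)COC1=O | intermediate
24 | tert-butyl (3S,5R,6E,10E,14E)-5-[(tert-butyldimethylsilyl)oxy]-3-(hydroxymethyl)-15-iodo-6,10,14-trimethylpentadeca-6,10,14-trienoate | I/C=C(\C)CC/C=C(\C)CC/C=C(\C)[C@H](O[Si](C)(C)C(C)(C)C)C[C@@H](CC(=O)OC(C)(C)C)CO | intermediate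
25 | tert-butyl (3S,5R,6E,10E,14E)-5-[(tert-butyldimethylsilyl)oxy]-3-formyl-15-iodo-6,10,14-trimethylpentadeca-6,10,14-trienoate (key-step precursor) | I/C=C(\C)CC/C=C(\C)CC/C=C(\C)[C@H](O[Si](C)(C)C(C)(C)C)C[C@H](C=O)CC(=O)OC(C)(C)C | intermediate
26 | C3-alkenylchromium dichloride derived from 25 (trivalent chromium, sulfonamide ligand omitted) | Cl[Cr](Cl)/C=C(\C)CC/C=C(\C)CC/C=C(\C)[C@H](O[Si](C)(C)C(C)(C)C)C[C@H](C=O)CC(=O)OC(C)(C)C | intermediate
27 | tert-butyl 2-[(1S,2R,3E,7E,11E,13R)-13-[(tert-butyldimethylsilyl)oxy]-2-hydroxy-4,8,12-trimethylcyclotetradeca-3,7,11-trien-1-yl]acetate (key-step product) | O[C@H]1/C=C(\C)CC/C=C(\C)CC/C=C(\C)[C@H](O[Si](C)(C)C(C)(C)C)C[C@H]1CC(=O)OC(C)(C)C | intermediate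
28 | potassium C2 alkoxide of 27 | [K+].[O-][C@H]1/C=C(\C)CC/C=C(\C)CC/C=C(\C)[C@H](O[Si](C)(C)C(C)(C)C)C[C@H]1CC(=O)OC(C)(C)C | intermediate
29 | (3aS,5R,6E,10E,14E,15aR)-5-[(tert-butyldimethylsilyl)oxy]-6,10,14-trimethyl-3a,4,5,8,9,12,13,15a-octahydrocyclotetradeca[b]furan-2(3H)-one (cis-fused lactone) | C1C(=O)O[C@H]2/C=C(\C)CC/C=C(\C)CC/C=C(\C)[C@H](O[Si](C)(C)C(C)(C)C)C[C@@H]12 | intermediate
30 | lithium enolate of 29 | C1=C([O-])O[C@H]2/C=C(\C)CC/C=C(\C)CC/C=C(\C)[C@H](O[Si](C)(C)C(C)(C)C)C[C@@H]12.[Li+] | intermediate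
31 | 3-[(dimethylamino)methyl] derivative of 29 (epimers at C3 of the lactone) | CN(C)CC1C(=O)O[C@H]2/C=C(\C)CC/C=C(\C)CC/C=C(\C)[C@H](O[Si](C)(C)C(C)(C)C)C[C@@H]12 | intermediate
32 | 3-[(trimethylammonio)methyl] derivative of 29, iodide | C[N+](C)(C)CC1C(=O)O[C@H]2/C=C(\C)CC/C=C(\C)CC/C=C(\C)[C@H](O[Si](C)(C)C(C)(C)C)C[C@@H]12.[I-] | intermediate
33 | (3aS,5R,6E,10E,14E,15aS)-5-[(tert-butyldimethylsilyl)oxy]-6,10,14-trimethyl-3-methylidene-3a,4,5,8,9,12,13,15a-octahydrocyclotetradeca[b]furan-2(3H)-one | C=C1C(=O)O[C@H]2/C=C(\C)CC/C=C(\C)CC/C=C(\C)[C@H](O[Si](C)(C)C(C)(C)C)C[C@@H]12 | intermediate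
34 | (3aS,5R,6E,10E,14E,15aS)-5-hydroxy-6,10,14-trimethyl-3-methylidene-3a,4,5,8,9,12,13,15a-octahydrocyclotetradeca[b]furan-2(3H)-one | C=C1C(=O)O[C@H]2/C=C(\C)CC/C=C(\C)CC/C=C(\C)[C@H](O)C[C@@H]12 | intermediate
35 | (3aS,5R,6E,10E,14E,15aS)-6,10,14-trimethyl-3-methylidene-2-oxo-2,3,3a,4,5,8,9,12,13,15a-decahydrocyclotetradeca[b]furan-5-yl acetate | C=C1C(=O)O[C@H]2/C=C(\C)CC/C=C(\C)CC/C=C(\C)[C@H](OC(C)=O)C[C@@H]12 | target

Total step count: 16
Longest linear sequence: 16 steps (1 → 35; the route is linear)

Steps most likely to fail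

Step 12. The risk is weak facial discrimination at the C2 carbonyl during ring closure: the conformational demands of the 14-membered transition state may override the ligand and deliver much of the C2 epimer. Fallback: starting from 25, the ring is closed without chiral ligand (CrCl2, NiCl2 cat., DMSO/THF, high dilution), which should give 27 together with its C2 epimer tert-butyl 2-[(1S,2S,3E,7E,11E,13R)-13-[(tert-butyldimethylsilyl)oxy]-2-hydroxy-4,8,12-trimethylcyclotetradeca-3,7,11-trien-1-yl]acetate F1. The unseparated mixture is oxidised with Dess–Martin periodinane to the macrocyclic enone tert-butyl 2-[(1S,3E,7E,11E,13R)-13-[(tert-butyldimethylsilyl)oxy]-4,8,12-trimethyl-2-oxocyclotetradeca-3,7,11-trien-1-yl]acetate F2. A Corey–Bakshi–Shibata reduction ((S)-2-methyl-CBS-oxazaborolidine, catecholborane, toluene, −78 °C), with the trisubstituted alkenyl group expected to act as the larger substituent, should then return 27. C2 is thus set by reagent-controlled 1,2-reduction instead of by the addition. The enone is kept cold and neutral because C1 is then α to a ketone. The same two operations recycle any C2 epimer separated in the main route.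

Step 3. The risk is poor site selectivity of the allylic oxidation among the three trisubstituted alkenes, together with over-oxidation, leaving little of the terminal E-enal. Fallback: starting from 7, the terminal alkene is singled out by electrophilic addition instead of an ene reaction. NBS in aqueous THF at 0 °C should give the terminal bromohydrin (6E,10E)-3-bromo-11-iodo-2,6,10-trimethylundeca-6,10-dien-2-ol F3. K2CO3 in MeOH closes it to the epoxide 2,2-dimethyl-3-[(3E,7E)-8-iodo-3,7-dimethylocta-3,7-dien-1-yl]oxirane F4. Periodic acid (H5IO6, THF/Et2O, 0 °C) cleaves the epoxide to (4E,8E)-9-iodo-4,8-dimethylnona-4,8-dienal F5 with loss of acetone. A Wittig reaction with the stabilised ylide Ph3P=C(CH3)CHO (toluene, 90 °C) rebuilds the E-2-methyl enal and comes back to the route at 9.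

Step 14. The risk is migration of the new exocyclic double bond into the lactone ring, or conjugate addition of amine to the new acceptor, during the basic quaternisation and elimination stages. Fallback: starting from 29, the lactone enolate (LiN(i-Pr)2, THF, −78 °C) is carboxylated with CO2 to the malonic half acid (3aS,5R,6E,10E,14E,15aR)-5-[(tert-butyldimethylsilyl)oxy]-6,10,14-trimethyl-2-oxo-2,3,3a,4,5,8,9,12,13,15a-decahydrocyclotetradeca[b]furan-3-carboxylic acid F6 (epimers at C3). Treatment with aqueous formaldehyde and diethylamine in an acetic acid/sodium acetate buffer at rt should bring about Mannich addition and decarboxylative loss of the amine under weakly acidic conditions, coming back to the route at 33.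

Further compounds
F1 | step 12 | tert-butyl 2-[(1S,2S,3E,7E,11E,13R)-13-[(tert-butyldimethylsilyl)oxy]-2-hydroxy-4,8,12-trimethylcyclotetradeca-3,7,11-trien-1-yl]acetate | O[C@@H]1/C=C(\C)CC/C=C(\C)CC/C=C(\C)[C@H](O[Si](C)(C)C(C)(C)C)C[C@H]1CC(=O)OC(C)(C)C
F2 | step 12 | tert-butyl 2-[(1S,3E,7E,11E,13R)-13-[(tert-butyldimethylsilyl)oxy]-4,8,12-trimethyl-2-oxocyclotetradeca-3,7,11-trien-1-yl]acetate | O=C1/C=C(\C)CC/C=C(\C)CC/C=C(\C)[C@H](O[Si](C)(C)C(C)(C)C)C[C@H]1CC(=O)OC(C)(C)C
F3 | step 3 | (6E,10E)-3-bromo-11-iodo-2,6,10-trimethylundeca-6,10-dien-2-ol (racemic at C3) | I/C=C(\C)CC/C=C(\C)CCC(Br)C(C)(C)O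
F4 | step 3 | 2,2-dimethyl-3-[(3E,7E)-8-iodo-3,7-dimethylocta-3,7-dien-1-yl]oxirane (racemic) | I/C=C(\C)CC/C=C(\C)CCC1OC1(C)C
F5 | step 3 | (4E,8E)-9-iodo-4,8-dimethylnona-4,8-dienal | I/C=C(\C)CC/C=C(\C)CCC=O
F6 | step 14 | (3aS,5R,6E,10E,14E,15aR)-5-[(tert-butyldimethylsilyl)oxy]-6,10,14-trimethyl-2-oxo-2,3,3a,4,5,8,9,12,13,15a-decahydrocyclotetradeca[b]furan-3-carboxylic acid (epimers at C3) | OC(=O)C1C(=O)O[C@H]2/C=C(\C)CC/C=C(\C)CC/C=C(\C)[C@H](O[Si](C)(C)C(C)(C)C)C[C@@H]12
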